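**Retrosynthetic overview**

1. Target (locants used throughout: C1 OMe bridgehead, C2 CHOH, C3 CHOMe, C4 CH2, C5 allyl bridgehead, C6 CHMe, C7 CHAr, C8 C=O) ⇐ C5 bridgehead carboxylic acid; the allyl group enters last by decarboxylative radical allylation, which cannot invert a bridgehead.
2. Bridgehead acid ⇐ α-(methoxyacetyl)-α-(2-methoxy-3-oxopropyl)-γ-aryl-γ-butyrolactone: one acid-triggered operation uses the MeO–CH2 carbon (C1) twice, C1–C2 (aldol, six-membered ring) and C1–C7 (capture of the benzylic cation released from the lactone, five-membered ring).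
3. Quaternary C5 ⇐ Michael addition of the acyl-lactone to 2-methoxyacrolein anti to the ring methyl; after the lactone-to-carbocycle ring switch this chain is the bridge cis to the C6 methyl.
4. Acyl-lactone ⇐ trans-β-methyl-γ-aryl-γ-butyrolactone + methyl methoxyacetate; lactone ⇐ catalytic asymmetric anti-crotylation of 3,4,5-trimethoxybenzaldehyde, hydroboration, oxidative lactonisation (C6 is the only centre taken from the catalyst).
5. Ring order: γ-lactone first, as a temporary template; then both carbocycles of the bicyclo[3.2.1]octane in one operation.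

Assumption: (R)-TRIP is taken to show the same facial sense as reported for benzaldehyde; if it proves opposite, (S)-TRIP is used and nothing else changes.

**Route**

Step 1
Reactants: 1 3,4,5-trimethoxybenzaldehyde; 2 (E)-crotylboronic acid pinacol ester
Product: 3 (1R,2R)-2-methyl-1-(3,4,5-trimethoxyphenyl)but-3-en-1-ol
Conditions: (R)-TRIP [(R)-3,3′-bis(2,4,6-triisopropylphenyl)-1,1′-binaphthyl-2,2′-diyl hydrogen phosphate] (5 mol%), toluene, −30 °C; aq. work-up
Reagents that add atoms: none
Why: Chiral-phosphoric-acid-catalysed crotylboration through a closed six-membered chair transition state; the E-boronate gives the anti adduct and the catalyst selects the aldehyde face, fixing the methyl-bearing carbon (future C6) as R, while the carbinol centre is erased in step 7.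

Step 2
Reactants: 3 (1R,2R)-2-methyl-1-(3,4,5-trimethoxyphenyl)but-3-en-1-ol
Product: 4 (1R,2R)-2-methyl-1-(3,4,5-trimethoxyphenyl)butane-1,4-diol
Conditions: 9-BBN (2.2 equiv), THF, 0 °C → rt; then NaOH, H2O2
Reagents that add atoms: hydrogen peroxide, OO
Why: Anti-Markovnikov hydroboration–oxidation of the terminal alkene with a bulky borane places OH on the terminal carbon and touches no stereocentre.

Step 3
Reactants: 4 (1R,2R)-2-methyl-1-(3,4,5-trimethoxyphenyl)butane-1,4-diol
Product: 5 (4R,5R)-4-methyl-5-(3,4,5-trimethoxyphenyl)oxolan-2-one (trans)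
Conditions: TEMPO (10 mol%), PhI(OAc)2 (2.5 equiv), CH2Cl2, rt
Reagents that add atoms: none
Why: Oxoammonium oxidation is selective for the primary alcohol; the aldehyde closes to the lactol with the benzylic OH and is oxidised on to the γ-lactone (oxidative lactonisation), trans because the diol is anti.

Step 4
Reactants: 5 (4R,5R)-4-methyl-5-(3,4,5-trimethoxyphenyl)oxolan-2-one; 6 methyl methoxyacetate
Product: 7 (3S,4R,5R)-3-(methoxyacetyl)-4-methyl-5-(3,4,5-trimethoxyphenyl)oxolan-2-one
Conditions: LiN(iPr)2 (2.2 equiv), THF, −78 °C; 6, −78 → −20 °C; aq. NH4Cl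
Reagents that add atoms: none
Why: Crossed Claisen condensation of the lactone lithium enolate with the ester, driven by deprotonation of the β-keto lactone by the second equivalent of base; the new C3 centre is epimerisable and settles trans to the 4-methyl group.

Step 5
Reactants: 8 1,1,2-trimethoxyethane; 9 formaldehyde
Product: 11 2-methoxyacrolein, via methoxyacetaldehyde 10 (not isolated)
Conditions: 1 M HCl (cat.), H2O, 50 °C; then aq. CH2O, pyrrolidine (10 mol%), EtCO2H (10 mol%), iPrOH, 45 °C
Reagents that add atoms: water, O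
Why: Acetal hydrolysis followed by amine/acid-catalysed α-methylenation of the aldehyde (Mannich condensation then elimination); no stereocentre.

Step 6
Reactants: 7 (3S,4R,5R)-3-(methoxyacetyl)-4-methyl-5-(3,4,5-trimethoxyphenyl)oxolan-2-one; 11 2-methoxyacrolein
Product: 12 (3R,4R,5R)-3-(methoxyacetyl)-3-(2-methoxy-3-oxopropyl)-4-methyl-5-(3,4,5-trimethoxyphenyl)oxolan-2-one (both epimers at the side-chain CHOMe)
Conditions: Et3N (10 mol%), CH2Cl2, 0 °C → rt
Reagents that add atoms: none
Why: Base-catalysed Michael addition of the soft β-keto lactone enolate; the enal approaches the planar enolate anti to the adjacent 4-methyl group, so the quaternary centre (future C5) carries the chain trans to methyl on the lactone, and the unselective α-methoxy aldehyde centre is corrected in step 7.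

Step 7
Reactants: 12 (3R,4R,5R)-3-(methoxyacetyl)-3-(2-methoxy-3-oxopropyl)-4-methyl-5-(3,4,5-trimethoxyphenyl)oxolan-2-one
Product: 14 (1R,3R,4R,5R,6R,7S)-4-hydroxy-3,5-dimethoxy-7-methyl-8-oxo-6-(3,4,5-trimethoxyphenyl)bicyclo[3.2.1]octane-1-carboxylic acid, via spiro aldol lactone 13 (not isolated)
Conditions: Sc(OTf)3 (10 mol%), (CF3)2CHOH/CH2Cl2 1:4, 0 °C, then 40 °C
Reagents that add atoms: none
Why: Proposed new method: Sc(OTf)3 first promotes intramolecular aldol addition of the only available ketone enol (C1, since C5 is quaternary) to the aldehyde through a chelated chair-like transition state, then on warming ionises the electron-rich benzylic lactone C–O bond so that the same carbon, now a ring enol, captures the cation on the face that puts aryl exo and trans to the C6 methyl and closes the bicycle, while reversible aldol and enolisation of the α-methoxy aldehyde funnel C2 and C3 to the hydrogen-bonded axial OH and the equatorial OMe, and the ring switch turns the chain that was trans to methyl on the lactone into the bridge cis to it; the closest known reaction types are the Lewis-acid-mediated benzylic ring opening of γ-aryl lactones (Haworth-type Friedel–Crafts chemistry) and the acid-induced 1,3 O-to-C shift that converts 2-aryl-hydrobenzofuran neolignans into bicyclo[3.2.1]octanoids.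

Step 8
Reactants: 14 (1R,3R,4R,5R,6R,7S)-4-hydroxy-3,5-dimethoxy-7-methyl-8-oxo-6-(3,4,5-trimethoxyphenyl)bicyclo[3.2.1]octane-1-carboxylic acid; 15 allyl phenyl sulfone
Product: 16 (1R,2R,3R,5S,6S,7R)-2-hydroxy-1,3-dimethoxy-6-methyl-5-(prop-2-en-1-yl)-7-(3,4,5-trimethoxyphenyl)bicyclo[3.2.1]octan-8-one
Conditions: [Ir(dF(CF3)ppy)2(dtbbpy)]PF6 (2 mol%), K2HPO4 (1.5 equiv), 15 (5 equiv), DMSO, blue LEDs, rt
Reagents that add atoms: none
Why: Photoredox decarboxylative radical allylation: the excited photocatalyst oxidises the carboxylate, loss of CO2 gives the bridgehead radical, which adds to the allyl sulfone and expels the sulfonyl radical (SH2′); a bridgehead cannot invert, so C5 keeps the configuration set in step 6.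

**Compound list**

1 | 3,4,5-trimethoxybenzaldehyde | COc1cc(C=O)cc(OC)c1OC | starting material
2 | (E)-crotylboronic acid pinacol ester | C/C=C/CB1OC(C)(C)C(C)(C)O1 | starting material
3 | (1R,2R)-2-methyl-1-(3,4,5-trimethoxyphenyl)but-3-en-1-ol (anti) | C=C[C@@H](C)[C@@H](O)c1cc(OC)c(OC)c(OC)c1 | intermediate
4 | (1R,2R)-2-methyl-1-(3,4,5-trimethoxyphenyl)butane-1,4-diol | OCC[C@@H](C)[C@@H](O)c1cc(OC)c(OC)c(OC)c1 | intermediate
5 | (4R,5R)-4-methyl-5-(3,4,5-trimethoxyphenyl)oxolan-2-one (trans) | O=C1C[C@@H](C)[C@H](c2cc(OC)c(OC)c(OC)c2)O1 | intermediate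
6 | methyl methoxyacetate | COCC(=O)OC | starting material
7 | (3S,4R,5R)-3-(methoxyacetyl)-4-methyl-5-(3,4,5-trimethoxyphenyl)oxolan-2-one | COCC(=O)[C@@H]1[C@@H](C)[C@H](c2cc(OC)c(OC)c(OC)c2)OC1=O | intermediate
8 | 1,1,2-trimethoxyethane | COCC(OC)OC | starting material
9 | formaldehyde | C=O | starting material
10 | methoxyacetaldehyde | COCC=O | intermediate
11 | 2-methoxyacrolein (2-methoxyprop-2-enal) | C=C(OC)C=O | intermediate
12 | (3R,4R,5R)-3-(methoxyacetyl)-3-(2-methoxy-3-oxopropyl)-4-methyl-5-(3,4,5-trimethoxyphenyl)oxolan-2-one, both epimers at the side-chain CHOMe | COCC(=O)[C@@]1(CC(OC)C=O)[C@@H](C)[C@H](c2cc(OC)c(OC)c(OC)c2)OC1=O | intermediate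
13 | (3R,4R,5R)-8-hydroxy-7,9-dimethoxy-4-methyl-3-(3,4,5-trimethoxyphenyl)-2-oxaspiro[4.5]decane-1,6-dione, epimer mixture at positions 7 to 9 | O=C1O[C@@H](c3cc(OC)c(OC)c(OC)c3)[C@H](C)[C@@]12CC(OC)C(O)C(OC)C2=O | intermediate
14 | (1R,3R,4R,5R,6R,7S)-4-hydroxy-3,5-dimethoxy-7-methyl-8-oxo-6-(3,4,5-trimethoxyphenyl)bicyclo[3.2.1]octane-1-carboxylic acid | OC(=O)[C@@]12C[C@@H](OC)[C@@H](O)[C@@](OC)(C1=O)[C@@H](c1cc(OC)c(OC)c(OC)c1)[C@@H]2C | intermediate
15 | allyl phenyl sulfone | C=CCS(=O)(=O)c1ccccc1 | starting material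
16 | (1R,2R,3R,5S,6S,7R)-2-hydroxy-1,3-dimethoxy-6-methyl-5-(prop-2-en-1-yl)-7-(3,4,5-trimethoxyphenyl)bicyclo[3.2.1]octan-8-one | C=CC[C@@]12C[C@@H](OC)[C@@H](O)[C@@](OC)(C1=O)[C@@H](c1cc(OC)c(OC)c(OC)c1)[C@@H]2C | target

**Step count and risks**

Total: 8 steps. Longest linear sequence: 7 (steps 1, 2, 3, 4, 6, 7, 8); step 5 makes the three-carbon acceptor.

Step 7 is the main risk. The lactone may ionise too slowly under catalytic Sc(OTf)3. The cation may lose a proton to give the styrene and so scramble C6. The enol oxygen may trap the cation and the O-alkylated isomer may persist. The C2 epimer ratio rests on equilibration. The fallback sets out from 12 and comes back at 14. The aldol is run alone with DBU (10 mol%, CH2Cl2) and 13 is isolated. TMSOTf and 2,6-lutidine (CH2Cl2, −78 → 0 °C) then convert 13 into (3R,4R,5R)-7,9-dimethoxy-4-methyl-3-(3,4,5-trimethoxyphenyl)-6,8-bis(trimethylsilyloxy)-2-oxaspiro[4.5]dec-6-en-1-one F1. In F1 the preformed silyl enol ether attacks the benzylic cation that the silyl triflate releases from the lactone (Mukaiyama-type benzylation). Aqueous acid then frees the acid and the alcohol to give 14.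

Step 8 is the second risk. The excited photocatalyst may oxidise the trimethoxyarene instead of the carboxylate. The hindered bridgehead radical may add slowly to an unactivated allyl sulfone and be reduced instead. The fallback sets out from 14 and comes back at 16. Coupling with N-hydroxyphthalimide (DIC, DMAP cat., CH2Cl2) gives 1,3-dioxoisoindolin-2-yl (1R,3R,4R,5R,6R,7S)-4-hydroxy-3,5-dimethoxy-7-methyl-8-oxo-6-(3,4,5-trimethoxyphenyl)bicyclo[3.2.1]octane-1-carboxylate F2. The radical is then made by single-electron reduction rather than oxidation (Ru(bpy)3(PF6)2, Hantzsch ester, iPr2NEt, blue light) and trapped with 15 to give 16.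

Step 6 is the third risk. 2-Methoxyacrolein is a deactivated acceptor that polymerises easily, and 1,2-addition or a low anti-to-methyl ratio is possible. The fallback sets out from 7 and comes back at 12. C-Alkylation with 3-bromo-2-methoxyprop-1-ene (K2CO3, acetone) gives (3R,4R,5R)-3-(methoxyacetyl)-3-(2-methoxyprop-2-en-1-yl)-4-methyl-5-(3,4,5-trimethoxyphenyl)oxolan-2-one F3. Hydroboration of the enol ether with pinacolborane and Rh(PPh3)3Cl (2 mol%), then NaBO3 oxidation, gives (3R,4R,5R)-3-(3-hydroxy-2-methoxypropyl)-3-(methoxyacetyl)-4-methyl-5-(3,4,5-trimethoxyphenyl)oxolan-2-one F4. Dess–Martin oxidation of F4 gives 12.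

**Further compounds**

F1 | step 7 | (3R,4R,5R)-7,9-dimethoxy-4-methyl-3-(3,4,5-trimethoxyphenyl)-6,8-bis(trimethylsilyloxy)-2-oxaspiro[4.5]dec-6-en-1-one | O=C1O[C@@H](c3cc(OC)c(OC)c(OC)c3)[C@H](C)[C@@]12CC(OC)C(O[Si](C)(C)C)C(OC)=C2O[Si](C)(C)C
F2 | step 8 | 1,3-dioxoisoindolin-2-yl (1R,3R,4R,5R,6R,7S)-4-hydroxy-3,5-dimethoxy-7-methyl-8-oxo-6-(3,4,5-trimethoxyphenyl)bicyclo[3.2.1]octane-1-carboxylate | O=C(ON1C(=O)c2ccccc2C1=O)[C@@]12C[C@@H](OC)[C@@H](O)[C@@](OC)(C1=O)[C@@H](c1cc(OC)c(OC)c(OC)c1)[C@@H]2C
F3 | step 6 | (3R,4R,5R)-3-(methoxyacetyl)-3-(2-methoxyprop-2-en-1-yl)-4-methyl-5-(3,4,5-trimethoxyphenyl)oxolan-2-one | COCC(=O)[C@@]1(CC(=C)OC)[C@@H](C)[C@H](c2cc(OC)c(OC)c(OC)c2)OC1=O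
F4 | step 6 | (3R,4R,5R)-3-(3-hydroxy-2-methoxypropyl)-3-(methoxyacetyl)-4-methyl-5-(3,4,5-trimethoxyphenyl)oxolan-2-one, both epimers at the side-chain CHOMe | COCC(=O)[C@@]1(CC(OC)CO)[C@@H](C)[C@H](c2cc(OC)c(OC)c(OC)c2)OC1=O
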